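Ring A (labdane numbering) is treated as a Diels–Alder retron: its C3–C4 and C5–C10 bonds flank the C4(CH3)2–C5H unit, and C5–C10 is also the ring A/ring B fusion bond. An acyclic 1,7,9-decatrien-3-one carrying the whole side chain is therefore cyclised in one Lewis-acid-promoted intramolecular [4+2] step. The C4=C5 bond of a β,β-dimethyl enone (temporary C6 ketone) adds to the C10=C1–C2=C3 diene, closing both rings and creating C5 and quaternary C10 under control of the C9 stereocentre. A Johnson–Claisen rearrangement relays C9 from an alkynyl carbinol made from geraniol. The C6 ketone is later removed through its enol triflate, which also delivers the C7=C8 enoate.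

Key step: step 9

Remark: atoms are named in labdane numbering (C1–C10 decalin, C11–C16 side chain, C17 = carboxyl carbon on C8, C18/C19 on C4, C20 on C10); O15 is carried as a TBS ether and acylated last because the isobutyrate would not survive the enolate, Grignard and saponification steps.

Step 1
Reactants: 1 geraniol
Product: 2 geranyl tert-butyldimethylsilyl ether
Conditions: TBSCl, imidazole, DMF, 0 °C to rt
Reagents that add atoms: tert-butyldimethylsilyl chloride, CC(C)(C)[Si](C)(C)Cl
Why: Routine silylation of the primary allylic alcohol gives a base-stable mask for O15.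

Step 2
Reactants: 2 geranyl tert-butyldimethylsilyl ether
Product: 4 (2E,6E)-8-(tert-butyldimethylsilyloxy)-2,6-dimethylocta-2,6-dienal, via allylic alcohol 3 (not isolated)
Conditions: SeO2 (cat.), t-BuOOH, salicylic acid (cat.), CH2Cl2, rt; then MnO2, CH2Cl2, rt
Reagents that add atoms: tert-butyl hydroperoxide, CC(C)(C)OO
Why: Catalytic SeO2 allylic oxidation (ene reaction then [2,3]-sigmatropic shift) should attack the E-methyl group of the electron-richer distal trisubstituted alkene, and MnO2 takes the crude allylic alcohol on to the (E)-enal whose carbonyl carbon becomes C1.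

Step 3
Reactants: 4 (2E,6E)-8-(tert-butyldimethylsilyloxy)-2,6-dimethylocta-2,6-dienal; 5 (trimethylsilyl)acetylene
Product: 6 (3R,4E,8E)-10-(tert-butyldimethylsilyloxy)-4,8-dimethyl-1-(trimethylsilyl)deca-4,8-dien-1-yn-3-ol
Conditions: ProPhenol ligand (antipode that gives 3R, 20 mol %), Me2Zn, Ph3PO (cat.), toluene, 4 °C; H2O quench
Reagents that add atoms: none
Why: Zinc–ProPhenol-catalysed enantioselective alkynylation of the α-branched enal, in which the dinuclear zinc catalyst delivers the alkynylzinc to one aldehyde face and so sets the C1 carbinol (3R) that is later relayed to C9.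

Step 4
Reactants: 6 (3R)-alkynyl alkenyl carbinol; 7 trimethyl orthoacetate
Product: 9 methyl (3S,4E)-3-[(3E)-5-(tert-butyldimethylsilyloxy)-3-methylpent-3-en-1-yl]-4-methyl-7-(trimethylsilyl)hept-4-en-6-ynoate, via ketene acetal 8 (not isolated)
Conditions: MeC(OMe)3 (excess), EtCO2H (cat.), xylene, 135 °C, MeOH distilled off
Reagents that add atoms: none
Why: Johnson–Claisen rearrangement through the allyl arm (the silyl-capped propargyl arm is slower) in a chair transition state with the alkynyl group pseudo-equatorial should give the (E)-enyne and transfer the carbinol chirality suprafacially across the (E)-alkene to C9 (3S) while forming the C8–C9 bond.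

Step 5
Reactants: 9 methyl ester from step 4; 10 2-bromo-N-methoxy-N-methylacetamide
Product: 11 methyl (2RS,3S,4E)-3-[(3E)-5-(tert-butyldimethylsilyloxy)-3-methylpent-3-en-1-yl]-2-{2-[methoxy(methyl)amino]-2-oxoethyl}-4-methyl-7-(trimethylsilyl)hept-4-en-6-ynoate
Conditions: LiN(i-Pr)2, THF, −78 °C; then 10, DMPU, −78 to −30 °C
Reagents that add atoms: none
Why: SN2 alkylation of the ester enolate with the activated α-bromo amide attaches C7 and the future C6 carbonyl carbon; C8 forms as an epimer mixture, which is harmless because C8 ends sp2.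

Step 6
Reactants: 11 Weinreb amide ester; 12 2-methylprop-1-enylmagnesium bromide
Product: 13 methyl (2RS,3S,4E)-3-[(3E)-5-(tert-butyldimethylsilyloxy)-3-methylpent-3-en-1-yl]-4-methyl-2-(4-methyl-2-oxopent-3-en-1-yl)-7-(trimethylsilyl)hept-4-en-6-ynoate
Conditions: (CH3)2C=CHMgBr (1.2 equiv), THF, −40 to −10 °C; H2O quench
Reagents that add atoms: none
Why: Weinreb ketone synthesis, in which the chelated tetrahedral intermediate prevents over-addition and the amide reacts ahead of the methyl ester, gives the β,β-dimethyl enone C4=C5–C6=O.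

Step 7
Reactants: 13 silylated enynyl enone
Product: 14 methyl (2RS,3S,4E)-3-[(3E)-5-(tert-butyldimethylsilyloxy)-3-methylpent-3-en-1-yl]-4-methyl-2-(4-methyl-2-oxopent-3-en-1-yl)hept-4-en-6-ynoate
Conditions: K2CO3 (cat.), MeOH, 0 °C
Reagents that add atoms: none
Why: Mild methanolysis cleaves only the alkynyl C–Si bond; the alkyl TBS ether and the methyl ester are unaffected in methanol.

Step 8
Reactants: 14 terminal enyne
Product: 15 methyl (2RS,3S,4E)-3-[(3E)-5-(tert-butyldimethylsilyloxy)-3-methylpent-3-en-1-yl]-4-methyl-2-(4-methyl-2-oxopent-3-en-1-yl)hepta-4,6-dienoate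
Conditions: H2 (1 atm), Pd/CaCO3 poisoned with Pb(OAc)2, quinoline, EtOAc, rt
Reagents that add atoms: none
Why: Lindlar semi-hydrogenation of the terminal alkyne should stop at the vinyl group and give the (E)-C10=C1–C2=C3 diene without touching the trisubstituted alkenes or the enone.

Step 9
Reactants: 15 dienyl enone (a substituted 1,7,9-decatrien-3-one)
Product: 17 methyl (5αH,8βH,9αH,10β-methyl,13E)-15-(tert-butyldimethylsilyloxy)-6-oxolabda-1,13-dien-17-oate, via kinetic cycloadduct 16 (not isolated)
Conditions: Me2AlCl (1.5 equiv), CH2Cl2, −78 to −20 °C; H2O quench; then NaOMe (cat.), MeOH, rt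
Reagents that add atoms: none
Why: Me2AlCl binds the C6 carbonyl and the enone C4=C5 adds across the C10=C1–C2=C3 diene in a concerted but asynchronous type 1 intramolecular Diels–Alder reaction, the C3–C4 bond (unhindered diene terminus to enone β-carbon) running ahead of C5–C10 so that charge builds at the methyl-stabilised C10; the closest known reactions are Lewis-acid-promoted cyclisations of 1,7,9-decatrien-3-ones and the AlCl3-mediated addition of mesityl oxide to 1,3-pentadiene, which has the same regiochemistry. Ring A closes by the [4+2] itself (both new bonds lie in it, leaving C1=C2), and ring B closes in the fused, tethered mode, the four-atom chain C6–C9 making C5–C10 a six-membered ring closure. Quaternary C10 is set relative to C9: in the chair-like exo-tether transition state the C9 side chain is pseudo-equatorial and anti to the forming C5–C10 bond while H9 lies in the diene plane, so C5 should add to the diene face that puts C20 and C11 cis. C5 should arise trans to C20 from the same geometry and, being α to the C6 ketone, is in any case equilibrated by NaOMe to the trans-fused ketone, which also converges the C8 epimers on the equatorial ester. The step needs regioselectivity, which the tether enforces and the enone/diene polarity matches, and facial selectivity at the diene, which rests on the C9 stereocentre and on the (E)-diene geometry from step 4 (C9 outside, C20 inside).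

Step 10
Reactants: 17 bicyclic keto ester
Product: 18 methyl (5αH,8βH,9αH,10β-methyl,13E)-15-(tert-butyldimethylsilyloxy)-6-oxolabd-13-en-17-oate
Conditions: H2 (3 atm), RhCl(PPh3)3 (10 mol %), benzene/EtOH, rt
Reagents that add atoms: none
Why: Homogeneous hydrogenation with RhCl(PPh3)3 should reduce the cis-disubstituted ring A alkene and leave the trisubstituted side-chain alkene and the ketone.

Step 11
Reactants: 18 saturated keto ester
Product: 19 methyl (5αH,8βH,9αH,10β-methyl,13E)-15-(tert-butyldimethylsilyloxy)-6-(trifluoromethanesulfonyloxy)labda-6,13-dien-17-oate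
Conditions: KN(SiMe3)2 (1.05 equiv), THF, −78 °C; PhNTf2, −78 to 0 °C
Reagents that add atoms: N-phenylbis(trifluoromethanesulfonimide), O=S(=O)(N(c1ccccc1)S(=O)(=O)C(F)(F)F)C(F)(F)F
Why: Kinetic deprotonation should occur at the C7 methylene (C5–H is shielded by the flanking quaternary C4 and C10 and the ester α-H is less acidic), and O-triflation of the enolate gives the Δ6 enol triflate.

Step 12
Reactants: 19 enol triflate
Product: 21 methyl (5αH,9αH,10β-methyl,13E)-15-(tert-butyldimethylsilyloxy)labda-7,13-dien-17-oate, via deconjugated ester 20 (not isolated)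
Conditions: Pd(OAc)2 (5 mol %), PPh3, HCO2H, n-Bu3N, DMF, 60 °C; then NaOMe (cat.), MeOH, 50 °C
Reagents that add atoms: none
Why: Palladium-catalysed formate reduction of the enol triflate (oxidative addition to zerovalent palladium, formate exchange, decarboxylation, reductive elimination) removes the C6 oxygen, and methoxide then moves the C6=C7 bond into conjugation through the C8 dienolate, which is protonated at C6.

Step 13
Reactants: 21 conjugated methyl ester
Product: 23 (5αH,9αH,10β-methyl,13E)-15-hydroxylabda-7,13-dien-17-oic acid, via silyl ether acid 22 (not isolated)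
Conditions: KOH, MeOH/H2O, 70 °C; then AcOH/THF/H2O (3:1:1), rt
Reagents that add atoms: potassium hydroxide, [K+].[OH-]
Why: Saponification of the hindered conjugated methyl ester is followed by mild acidic cleavage of the primary TBS ether; no stereocentre is epimerisable under these conditions.

Step 14
Reactants: 23 hydroxy acid; 24 isobutyric anhydride
Product: 25 (5S,9R,10S,13E)-15-(2-methylpropanoyloxy)labda-7,13-dien-17-oic acid (target)
Conditions: (i-PrCO)2O (1.2 equiv), pyridine, DMAP (cat.), CH2Cl2, 0 °C; aq. NaHCO3/THF, then dilute acid work-up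
Reagents that add atoms: none
Why: DMAP-catalysed acylation of the primary allylic alcohol should be much faster than mixed-anhydride formation at the hindered conjugated acid, and any mixed anhydride is hydrolysed at its less hindered isobutyryl carbonyl during the aqueous work-up.

Compound list
1 | geraniol, (2E)-3,7-dimethylocta-2,6-dien-1-ol | CC(C)=CCC/C(C)=C/CO | starting material
2 | geranyl tert-butyldimethylsilyl ether | CC(C)=CCC/C(C)=C/CO[Si](C)(C)C(C)(C)C | intermediate
3 | (2E,6E)-8-(tert-butyldimethylsilyloxy)-2,6-dimethylocta-2,6-dien-1-ol (not isolated) | OC/C(C)=C/CC/C(C)=C/CO[Si](C)(C)C(C)(C)C | intermediate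
4 | (2E,6E)-8-(tert-butyldimethylsilyloxy)-2,6-dimethylocta-2,6-dienal | O=C/C(C)=C/CC/C(C)=C/CO[Si](C)(C)C(C)(C)C | intermediate
5 | (trimethylsilyl)acetylene | C#C[Si](C)(C)C | starting material
6 | (3R,4E,8E)-10-(tert-butyldimethylsilyloxy)-4,8-dimethyl-1-(trimethylsilyl)deca-4,8-dien-1-yn-3-ol | C[Si](C)(C)C#C[C@H](O)/C(C)=C/CC/C(C)=C/CO[Si](C)(C)C(C)(C)C | intermediate
7 | trimethyl orthoacetate | COC(C)(OC)OC | starting material
8 | mixed ketene acetal of 6, (3R)-3-[(1-methoxyethenyl)oxy] derivative (not isolated) | C[Si](C)(C)C#C[C@H](OC(=C)OC)/C(C)=C/CC/C(C)=C/CO[Si](C)(C)C(C)(C)C | intermediate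
9 | methyl (3S,4E)-3-[(3E)-5-(tert-butyldimethylsilyloxy)-3-methylpent-3-en-1-yl]-4-methyl-7-(trimethylsilyl)hept-4-en-6-ynoate | COC(=O)C[C@H](CC/C(C)=C/CO[Si](C)(C)C(C)(C)C)/C(C)=C/C#C[Si](C)(C)C | intermediate
10 | 2-bromo-N-methoxy-N-methylacetamide | BrCC(=O)N(C)OC | starting material
11 | methyl (2RS,3S,4E)-3-[(3E)-5-(tert-butyldimethylsilyloxy)-3-methylpent-3-en-1-yl]-2-{2-[methoxy(methyl)amino]-2-oxoethyl}-4-methyl-7-(trimethylsilyl)hept-4-en-6-ynoate (C8 epimers) | COC(=O)C(CC(=O)N(C)OC)[C@H](CC/C(C)=C/CO[Si](C)(C)C(C)(C)C)/C(C)=C/C#C[Si](C)(C)C | intermediate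
12 | 2-methylprop-1-enylmagnesium bromide | CC(C)=C[Mg]Br | starting material
13 | methyl (2RS,3S,4E)-3-[(3E)-5-(tert-butyldimethylsilyloxy)-3-methylpent-3-en-1-yl]-4-methyl-2-(4-methyl-2-oxopent-3-en-1-yl)-7-(trimethylsilyl)hept-4-en-6-ynoate | COC(=O)C(CC(=O)C=C(C)C)[C@H](CC/C(C)=C/CO[Si](C)(C)C(C)(C)C)/C(C)=C/C#C[Si](C)(C)C | intermediate
14 | methyl (2RS,3S,4E)-3-[(3E)-5-(tert-butyldimethylsilyloxy)-3-methylpent-3-en-1-yl]-4-methyl-2-(4-methyl-2-oxopent-3-en-1-yl)hept-4-en-6-ynoate | COC(=O)C(CC(=O)C=C(C)C)[C@H](CC/C(C)=C/CO[Si](C)(C)C(C)(C)C)/C(C)=C/C#C | intermediate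
15 | methyl (2RS,3S,4E)-3-[(3E)-5-(tert-butyldimethylsilyloxy)-3-methylpent-3-en-1-yl]-4-methyl-2-(4-methyl-2-oxopent-3-en-1-yl)hepta-4,6-dienoate | COC(=O)C(CC(=O)C=C(C)C)[C@H](CC/C(C)=C/CO[Si](C)(C)C(C)(C)C)/C(C)=C/C=C | intermediate
16 | kinetic cycloadduct, methyl (9αH,10β-methyl,13E)-15-(tert-butyldimethylsilyloxy)-6-oxolabda-1,13-dien-17-oate as C5/C8 epimer mixture (not isolated) | C/C(=C\CO[Si](C)(C)C(C)(C)C)CC[C@H]1C(C(=O)OC)CC(=O)C2C(C)(C)CC=C[C@]12C | intermediate
17 | methyl (5αH,8βH,9αH,10β-methyl,13E)-15-(tert-butyldimethylsilyloxy)-6-oxolabda-1,13-dien-17-oate (trans-fused, ester equatorial) | C/C(=C\CO[Si](C)(C)C(C)(C)C)CC[C@H]1[C@H](C(=O)OC)CC(=O)[C@H]2C(C)(C)CC=C[C@]12C | intermediate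
18 | methyl (5αH,8βH,9αH,10β-methyl,13E)-15-(tert-butyldimethylsilyloxy)-6-oxolabd-13-en-17-oate | C/C(=C\CO[Si](C)(C)C(C)(C)C)CC[C@H]1[C@H](C(=O)OC)CC(=O)[C@H]2C(C)(C)CCC[C@]12C | intermediate
19 | methyl (5αH,8βH,9αH,10β-methyl,13E)-15-(tert-butyldimethylsilyloxy)-6-(trifluoromethanesulfonyloxy)labda-6,13-dien-17-oate | C/C(=C\CO[Si](C)(C)C(C)(C)C)CC[C@H]1[C@H](C(=O)OC)C=C(OS(=O)(=O)C(F)(F)F)[C@H]2C(C)(C)CCC[C@]12C | intermediate
20 | methyl (5αH,8βH,9αH,10β-methyl,13E)-15-(tert-butyldimethylsilyloxy)labda-6,13-dien-17-oate (not isolated) | C/C(=C\CO[Si](C)(C)C(C)(C)C)CC[C@H]1[C@H](C(=O)OC)C=C[C@H]2C(C)(C)CCC[C@]12C | intermediate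
21 | methyl (5αH,9αH,10β-methyl,13E)-15-(tert-butyldimethylsilyloxy)labda-7,13-dien-17-oate | C/C(=C\CO[Si](C)(C)C(C)(C)C)CC[C@H]1C(C(=O)OC)=CC[C@H]2C(C)(C)CCC[C@]12C | intermediate
22 | (5αH,9αH,10β-methyl,13E)-15-(tert-butyldimethylsilyloxy)labda-7,13-dien-17-oic acid (not isolated) | C/C(=C\CO[Si](C)(C)C(C)(C)C)CC[C@H]1C(C(=O)O)=CC[C@H]2C(C)(C)CCC[C@]12C | intermediate
23 | (5αH,9αH,10β-methyl,13E)-15-hydroxylabda-7,13-dien-17-oic acid | C/C(=C\CO)CC[C@H]1C(C(=O)O)=CC[C@H]2C(C)(C)CCC[C@]12C | intermediate
24 | isobutyric anhydride | CC(C)C(=O)OC(=O)C(C)C | starting material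
25 | (5S,9R,10S,13E)-15-(2-methylpropanoyloxy)labda-7,13-dien-17-oic acid (CNP0191003.1) | C/C(=C\COC(=O)C(C)C)CC[C@H]1C(C(=O)O)=CC[C@H]2C(C)(C)CCC[C@]12C | target

Total step count: 14. Longest linear sequence: 14 steps (from geraniol; all other starting materials are commercial and enter directly).

Steps most likely to fail

Step 9 (key cycloaddition). The diene terminus C10 carries a cis (inside) methyl group, so cycloaddition may be sluggish and cationic isomerisation of the diene by the aluminium Lewis acid may compete. Facial selectivity may also be poor: an endo-tether transition state would place C20 trans to C11 and, after C5 equilibration, give the C9/C10 diastereomer. The fallback sets out from 15 and returns at 16. Compound 15 is treated with the bis(trimethylsilyl) ether of (R,R)-hydrobenzoin and TMSOTf (CH2Cl2, −78 °C) to give the chiral dioxolane, methyl (3S,4E)-3-[(3E)-5-(tert-butyldimethylsilyloxy)-3-methylpent-3-en-1-yl]-4-methyl-2-{[(4R,5R)-2-(2-methylprop-1-enyl)-4,5-diphenyl-1,3-dioxolan-2-yl]methyl}hepta-4,6-dienoate F1. Under the same conditions F1 ionises to a vinyl oxocarbenium ion and should undergo the known stepwise ionic Diels–Alder reaction: C3 attacks C4, then the enol ether carbon C5 closes on the C10 allyl cation. No planar s-cis diene and no aluminium reagent are needed, and the acetal adds reagent control of the dienophile face to the C9 control (the antipodal diol is used if it is the matched one). The product, the (4R,5R)-4,5-diphenyl-1,3-dioxolane ketal of 16 F2, is hydrolysed with PPTS in wet acetone to 16, which is equilibrated with NaOMe to 17 as in the route.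

Step 4 (Johnson–Claisen). The carbinol is both allylic and propargylic, so acid and heat may ionise it (racemisation or elimination), the propargyl arm may rearrange to an allene, and the slim alkynyl group may lower the E selectivity. The fallback sets out from 6 and returns at 9. Compound 6 is acetylated (Ac2O, pyridine, DMAP) to (3R,4E,8E)-10-(tert-butyldimethylsilyloxy)-4,8-dimethyl-1-(trimethylsilyl)deca-4,8-dien-1-yn-3-yl acetate F3. An Ireland–Claisen rearrangement of F3 (LiN(SiMe3)2, TMSCl, THF, −78 °C to rt, acidic work-up) proceeds through the same chair geometry without acid or high temperature and gives (3S,4E)-3-[(3E)-5-(tert-butyldimethylsilyloxy)-3-methylpent-3-en-1-yl]-4-methyl-7-(trimethylsilyl)hept-4-en-6-ynoic acid F4. Esterification of F4 with TMSCHN2 in MeOH/toluene gives 9.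

Step 3 (asymmetric alkynylation). Racemic background addition of the alkynylzinc or slow turnover with the α-branched enal may erode the enantiomeric purity that every later stereocentre depends on. The fallback sets out from 4 and returns at 6. LiC≡CSiMe3 (THF, −78 °C) is added to 4 to give the racemic carbinol, rac-(4E,8E)-10-(tert-butyldimethylsilyloxy)-4,8-dimethyl-1-(trimethylsilyl)deca-4,8-dien-1-yn-3-ol F5. Oxidation with MnO2 gives the ynone, (4E,8E)-10-(tert-butyldimethylsilyloxy)-4,8-dimethyl-1-(trimethylsilyl)deca-4,8-dien-1-yn-3-one F6. F6 is reduced by Noyori asymmetric transfer hydrogenation (RuCl(p-cymene)(TsDPEN), the enantiomer that gives 3R, i-PrOH) to 6.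

Further compounds
F1 | step 9 | methyl (3S,4E)-3-[(3E)-5-(tert-butyldimethylsilyloxy)-3-methylpent-3-en-1-yl]-4-methyl-2-{[(4R,5R)-2-(2-methylprop-1-enyl)-4,5-diphenyl-1,3-dioxolan-2-yl]methyl}hepta-4,6-dienoate | COC(=O)C(CC1(C=C(C)C)O[C@H](c2ccccc2)[C@@H](c2ccccc2)O1)[C@H](CC/C(C)=C/CO[Si](C)(C)C(C)(C)C)/C(C)=C/C=C
F2 | step 9 | (4R,5R)-4,5-diphenyl-1,3-dioxolane ketal of 16 | C/C(=C\CO[Si](C)(C)C(C)(C)C)CC[C@H]1C(C(=O)OC)CC3(O[C@H](c4ccccc4)[C@@H](c4ccccc4)O3)C2C(C)(C)CC=C[C@]12C
F3 | step 4 | (3R,4E,8E)-10-(tert-butyldimethylsilyloxy)-4,8-dimethyl-1-(trimethylsilyl)deca-4,8-dien-1-yn-3-yl acetate | C[Si](C)(C)C#C[C@H](OC(C)=O)/C(C)=C/CC/C(C)=C/CO[Si](C)(C)C(C)(C)C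
F4 | step 4 | (3S,4E)-3-[(3E)-5-(tert-butyldimethylsilyloxy)-3-methylpent-3-en-1-yl]-4-methyl-7-(trimethylsilyl)hept-4-en-6-ynoic acid | OC(=O)C[C@H](CC/C(C)=C/CO[Si](C)(C)C(C)(C)C)/C(C)=C/C#C[Si](C)(C)C
F5 | step 3 | rac-(4E,8E)-10-(tert-butyldimethylsilyloxy)-4,8-dimethyl-1-(trimethylsilyl)deca-4,8-dien-1-yn-3-ol | C[Si](C)(C)C#CC(O)/C(C)=C/CC/C(C)=C/CO[Si](C)(C)C(C)(C)C
F6 | step 3 | (4E,8E)-10-(tert-butyldimethylsilyloxy)-4,8-dimethyl-1-(trimethylsilyl)deca-4,8-dien-1-yn-3-one | C[Si](C)(C)C#CC(=O)/C(C)=C/CC/C(C)=C/CO[Si](C)(C)C(C)(C)C
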